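**Retrosynthetic overview** (carotenoid numbering; target = siphonein, 3R,3'R,6'R, all-trans chain)
1. Last operation: C19–C9 is made by Pd/Cu coupling of (tributylstannyl)methyl (E)-dodec-2-enoate with a C9–I bond; in the same flask, just before, C9=C10 is made by Wittig reaction of an α-iodo acyl ylide (C1–C9, β-ring) with a C27 apo-aldehyde (C10–C7', ε-ring).
2. Enabling feature: C9 is at once the α-carbon of the C8 ketone (C7H2–C8(=O)–C9) and the head of the heptaene C9=C10 … C7'=C8'. As an acyl-stabilised ylide carbon it takes up I+ and olefinates C10, and the resulting cross-conjugated C8(=O)–C9(I)=C10 iodide is activated for coupling. The hydroxyls on the β-ring (C3) and ε-ring (C3') stay free, so the three oxygens never have to be told apart.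
3. C27 aldehyde: two-carbon extension (HWE, DIBAL-H) of the C25 aldehyde obtained by Wittig reaction of the ε-ring C15 phosphonium salt with 2,7-dimethylocta-2,4,6-trienedial; (R)-α-ionone supplies C6', an enzymatic C–H hydroxylation sets C3'.
4. Ylide: (4R,6R)-actinol supplies C3; its enol triflate fixes C5=C6; C6–C7 by Pd coupling with a zinc ester enolate; C8–C9 by acylation of Ph3P=CH2.
5. No ring is formed: the β-ring (C1–C6) comes intact from actinol and the ε-ring (C1'–C6') intact from α-ionone.

Key step: step 13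

Assumption: (R)-α-ionone and (4R,6R)-actinol are bought enantiopure, the whole-cell P450 catalyst of step 6 is made by standard expression, and all polyenes are handled in the dark under argon.

Step 1
Reactants: 1 (4R,6R)-4-hydroxy-2,2,6-trimethylcyclohexan-1-one (actinol)
Product: 2 (4R,6R)-4-[(tert-butyldimethylsilyl)oxy]-2,2,6-trimethylcyclohexan-1-one
Conditions: TBSCl, imidazole, DMF, 23 °C
Reagents that add atoms: tert-butyldimethylsilyl chloride, CC(C)(C)[Si](C)(C)Cl
Why: Silyl ether formation on the unhindered secondary alcohol masks the hydroxyl for the strongly basic steps that follow and touches neither stereocentre.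

Step 2
Reactants: 2 TBS-actinol
Product: 4 (4R)-4-[(tert-butyldimethylsilyl)oxy]-2,6,6-trimethylcyclohex-1-en-1-yl trifluoromethanesulfonate, via potassium enolate 3 (not isolated)
Conditions: KHMDS, THF, −78 → 0 °C; then PhNTf2, −78 → 23 °C
Reagents that add atoms: N-phenylbis(trifluoromethanesulfonimide), O=S(=O)(N(c1ccccc1)S(=O)(=O)C(F)(F)F)C(F)(F)F
Why: The ketone can enolise only toward the methyl-bearing carbon because the other α-carbon is quaternary, so enol triflate formation fixes the future C5=C6 ring double bond regiospecifically, erases the superfluous methine stereocentre and leaves the carbinol centre untouched.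

Step 3
Reactants: 4 enol triflate
Product: 5 ethyl 2-[(4R)-4-[(tert-butyldimethylsilyl)oxy]-2,6,6-trimethylcyclohex-1-en-1-yl]acetate
Conditions: BrZnCH2CO2Et (3 equiv), Pd2(dba)3 (2.5 mol %), XPhos (10 mol %), THF, 60 °C
Reagents that add atoms: (2-ethoxy-2-oxoethyl)zinc bromide, CCOC(=O)C[Zn]Br
Why: Negishi-type cross-coupling of the alkenyl triflate with the Reformatsky zinc enolate forms C6–C7 and brings in C8 at the ester level, with a bulky electron-rich biarylphosphine chosen to serve oxidative addition and reductive elimination at the tetrasubstituted carbon.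

Step 4
Reactants: 5 ethyl ester
Product: 6 1-[(4R)-4-[(tert-butyldimethylsilyl)oxy]-2,6,6-trimethylcyclohex-1-en-1-yl]-3-(triphenyl-λ5-phosphanylidene)propan-2-one
Conditions: Ph3PCH3Br (2.2 equiv), NaHMDS (2.1 equiv), THF, 0 °C; then 5, 0 → 50 °C
Reagents that add atoms: methyltriphenylphosphonium bromide (as its ylide), [Br-].C[P+](c1ccccc1)(c1ccccc1)c1ccccc1
Why: Acylation of methylenetriphenylphosphorane by the ester, with the second ylide equivalent as base, gives the acyl-stabilised ylide (C8–C9 bond) directly, the ylide being nucleophilic enough to add to the ester but too weak a base to enolise the allylic C7 methylene irreversibly.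

Step 5
Reactants: 6 silylated keto ylide
Product: 8 1-[(4R)-4-hydroxy-2,6,6-trimethylcyclohex-1-en-1-yl]-3-(triphenyl-λ5-phosphanylidene)propan-2-one (hydroxy keto ylide), via phosphonium chloride 7 (not isolated)
Conditions: HCl (1.25 M in MeOH), 0 → 23 °C; then aq. Na2CO3, CH2Cl2
Reagents that add atoms: none
Why: Acidic methanolysis removes the silyl ether while the ylide is parked as its acid-stable acylmethylphosphonium chloride, and carbonate then regenerates the non-basic stabilised ylide (protecting-group removal).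

Step 6
Reactants: 9 (R)-α-ionone [(3E)-4-[(1R)-2,6,6-trimethylcyclohex-2-en-1-yl]but-3-en-2-one]
Product: 10 (3R,6R)-3-hydroxy-α-ionone [(3E)-4-[(1R,4R)-4-hydroxy-2,6,6-trimethylcyclohex-2-en-1-yl]but-3-en-2-one]
Conditions: E. coli whole cells co-expressing a P450 (whose identity is fixed by a screen for the 3R carbinol) with its ferredoxin and ferredoxin reductase, glucose, air, phosphate buffer pH 7.4, 30 °C
Reagents that add atoms: dioxygen, O=O
Why: P450 C–H hydroxylation (hydrogen abstraction and oxygen rebound) at the ring allylic methylene, a transformation described for α-ionone with bacterial P450s, in which the pocket of the chosen enzyme is expected to deliver the oxygen trans to the side chain so that the purchased 6R centre and the enzyme together should give the 3R carbinol.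

Step 7
Reactants: 10 (3R,6R)-3-hydroxy-α-ionone
Product: 11 (1E)-1-[(1R,4R)-4-hydroxy-2,6,6-trimethylcyclohex-2-en-1-yl]-3-methylpenta-1,4-dien-3-ol (epimer mixture at the new carbinol carbon)
Conditions: CH2=CHMgBr (3 equiv), THF, −78 → 0 °C; aq. NH4Cl
Reagents that add atoms: vinylmagnesium bromide, C=C[Mg]Br
Why: Grignard 1,2-addition to the methyl ketone (first equivalent consumed by the hydroxyl) gives the bis-allylic tertiary carbinol, whose new stereocentre is inconsequential because it is destroyed in the next step.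

Step 8
Reactants: 11 vinyl carbinol
Product: 12 [(2E,4E)-5-[(1R,4R)-4-hydroxy-2,6,6-trimethylcyclohex-2-en-1-yl]-3-methylpenta-2,4-dien-1-yl]triphenylphosphonium bromide
Conditions: PPh3·HBr (1.0 equiv), PPh3 (0.2 equiv), CH2Cl2, −10 → 23 °C
Reagents that add atoms: triphenylphosphine hydrobromide, [Br-].[PH+](c1ccccc1)(c1ccccc1)c1ccccc1
Why: The weak acid Ph3PH+ ionises only the tertiary bis-allylic alcohol and PPh3 captures the pentadienyl cation at its unhindered terminus (SN1' phosphonium salt formation, trisubstituted double bond under thermodynamic control), an acidity at which the secondary ring allylic alcohol and the doubly allylic C6' centre should stay intact.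

Step 9
Reactants: 12 C15 phosphonium bromide; 13 (2E,4E,6E)-2,7-dimethylocta-2,4,6-trienedial
Product: 15 (2E,4E,6E,8E,10E,12E)-13-[(1R,4R)-4-hydroxy-2,6,6-trimethylcyclohex-2-en-1-yl]-2,7,11-trimethyltrideca-2,4,6,8,10,12-hexaenal (C25 aldehyde), via phosphorus ylide 14 (not isolated)
Conditions: 13 (3 equiv), NaOMe (1.05 equiv), CH2Cl2/MeOH, −10 → 23 °C; then I2 (cat.), CH2Cl2, 23 °C, diffuse light
Reagents that add atoms: none
Why: Wittig olefination of the semi-stabilised allylic ylide with an excess of the symmetrical dialdehyde should stop at mono-condensation, and iodine-catalysed equilibration converts the unhindered cis isomer of the new disubstituted double bond into the all-E polyene.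

Step 10
Reactants: 15 C25 aldehyde
Product: 16 (2E,4E,6E,8E,10E,12E,14E)-15-[(1R,4R)-4-hydroxy-2,6,6-trimethylcyclohex-2-en-1-yl]-N-methoxy-N,4,9,13-tetramethylpentadeca-2,4,6,8,10,12,14-heptaenamide
Conditions: (EtO)2P(O)CH2C(O)N(OMe)Me (1.3 equiv), NaH (1.25 equiv), THF, 0 → 23 °C
Reagents that add atoms: diethyl [2-[methoxy(methyl)amino]-2-oxoethyl]phosphonate, CCOP(=O)(CC(=O)N(C)OC)OCC
Why: Horner–Wadsworth–Emmons olefination with the Weinreb amide phosphonate adds C11 and C10 with the E selectivity typical of this reagent and gives an acyl group that one reduction turns into the aldehyde, the preformed phosphonate anion being too weak a base to disturb the free hydroxyl.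

Step 11
Reactants: 16 Weinreb polyenamide
Product: 17 (2E,4E,6E,8E,10E,12E,14E)-15-[(1R,4R)-4-hydroxy-2,6,6-trimethylcyclohex-2-en-1-yl]-4,9,13-trimethylpentadeca-2,4,6,8,10,12,14-heptaenal (C27 apo-aldehyde)
Conditions: DIBAL-H (2.5 equiv), THF, −78 °C; aq. Rochelle salt
Reagents that add atoms: none
Why: Hydride reduction of the Weinreb amide stops at the chelated hemiaminal aluminate, which releases the polyenal only on work-up, so over-reduction is avoided.

Step 12
Reactants: 18 (2E)-dodec-2-enoic acid; 19 tributyl(iodomethyl)stannane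
Product: 20 (tributylstannyl)methyl (2E)-dodec-2-enoate
Conditions: Cs2CO3, DMF, 23 °C, dark
Reagents that add atoms: none
Why: SN2 O-alkylation of the caesium carboxylate by the iodomethylstannane gives an (acyloxymethyl)stannane that carries C19, the ester oxygen and the whole acyl chain as one nucleophilic unit.

Step 13
Reactants: 8 hydroxy keto ylide; 17 C27 apo-aldehyde; 20 stannylmethyl ester
Product: 23 siphonein [(3R,3'R,6'R)-3,3'-dihydroxy-8-oxo-7,8-dihydro-β,ε-caroten-19-yl (2E)-dodec-2-enoate], via iodo ylide 21 (not isolated), via polyene iodide 22 (not isolated)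
Conditions: 8 (1.3 equiv), NIS (1.25 equiv), THF, −20 °C; then 17 (1.0 equiv), 55 °C; then 20 (2 equiv), Pd2(dba)3 (5 mol %), AsPh3 (40 mol %), CuI (50 mol %), NMP, 23 → 40 °C; dark, argon throughout
Reagents that add atoms: none
Why: Proposed new method: the acyl ylide carbon C9 of 8 is iodinated by NIS to the α-iodo ylide 21, whose Wittig reaction with the C10 aldehyde of 17 gives the (9Z)-α-iodo enone 22; Pd(0) then inserts into the activated C9–I bond, the acyloxymethyl group passes from tin via copper to palladium (helped by coordination of its ester carbonyl), and reductive elimination forms C19–C9 with retention of geometry. The closest known reactions are the one-pot halogenation–Wittig olefination of stabilised ylides to (Z)-α-halo enoates and enones, the Stille coupling of α-iodo enones with (hydroxymethyl)tributylstannane and the Pd/Cu coupling of α-acyloxyalkylstannanes; what is new is the transfer of an unsubstituted acyloxymethyl group to an alkenyl iodide near ambient temperature and the telescoping of the two events. No ring is closed and no stereocentre is created; the only stereochemical issue is the C9=C10 geometry, set in the olefination by the usual preference of stabilised ylides for the isomer with the carbonyl trans to the β-substituent and carried through the coupling. The step needs iodination at C9 only (NIS is consumed by a slight excess of the far more nucleophilic ylide before the polyene is added), transfer of CH2O2CR rather than butyl (α-oxygen and carbonyl coordination), and survival of the allylic ester of the product toward Pd(0) (weak donor ligand, mild temperature, much faster oxidative addition to C–I).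

**Compound list**
1 | (4R,6R)-4-hydroxy-2,2,6-trimethylcyclohexan-1-one (actinol) | CC1(C)C[C@H](O)C[C@@H](C)C1=O | starting material
2 | (4R,6R)-4-[(tert-butyldimethylsilyl)oxy]-2,2,6-trimethylcyclohexan-1-one | CC1(C)C[C@H](O[Si](C)(C)C(C)(C)C)C[C@@H](C)C1=O | intermediate
3 | potassium (4R)-4-[(tert-butyldimethylsilyl)oxy]-2,6,6-trimethylcyclohex-1-en-1-olate | [K+].CC1=C([O-])C(C)(C)C[C@H](O[Si](C)(C)C(C)(C)C)C1 | intermediate
4 | (4R)-4-[(tert-butyldimethylsilyl)oxy]-2,6,6-trimethylcyclohex-1-en-1-yl trifluoromethanesulfonate | CC1=C(OS(=O)(=O)C(F)(F)F)C(C)(C)C[C@H](O[Si](C)(C)C(C)(C)C)C1 | intermediate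
5 | ethyl 2-[(4R)-4-[(tert-butyldimethylsilyl)oxy]-2,6,6-trimethylcyclohex-1-en-1-yl]acetate | CCOC(=O)CC1=C(C)C[C@@H](O[Si](C)(C)C(C)(C)C)CC1(C)C | intermediate
6 | 1-[(4R)-4-[(tert-butyldimethylsilyl)oxy]-2,6,6-trimethylcyclohex-1-en-1-yl]-3-(triphenyl-λ5-phosphanylidene)propan-2-one | O=C(CC1=C(C)C[C@@H](O[Si](C)(C)C(C)(C)C)CC1(C)C)C=P(c2ccccc2)(c2ccccc2)c2ccccc2 | intermediate
7 | [3-[(4R)-4-hydroxy-2,6,6-trimethylcyclohex-1-en-1-yl]-2-oxopropyl]triphenylphosphonium chloride | [Cl-].O=C(CC1=C(C)C[C@@H](O)CC1(C)C)C[P+](c2ccccc2)(c2ccccc2)c2ccccc2 | intermediate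
8 | 1-[(4R)-4-hydroxy-2,6,6-trimethylcyclohex-1-en-1-yl]-3-(triphenyl-λ5-phosphanylidene)propan-2-one | O=C(CC1=C(C)C[C@@H](O)CC1(C)C)C=P(c2ccccc2)(c2ccccc2)c2ccccc2 | intermediate
9 | (R)-α-ionone | CC(=O)/C=C/[C@H]1C(C)=CCCC1(C)C | starting material
10 | (3R,6R)-3-hydroxy-α-ionone | CC(=O)/C=C/[C@H]1C(C)=C[C@H](O)CC1(C)C | intermediate
11 | (1E)-1-[(1R,4R)-4-hydroxy-2,6,6-trimethylcyclohex-2-en-1-yl]-3-methylpenta-1,4-dien-3-ol | C=CC(C)(O)/C=C/[C@H]1C(C)=C[C@H](O)CC1(C)C | intermediate
12 | [(2E,4E)-5-[(1R,4R)-4-hydroxy-2,6,6-trimethylcyclohex-2-en-1-yl]-3-methylpenta-2,4-dien-1-yl]triphenylphosphonium bromide | [Br-].c2ccccc2[P+](c2ccccc2)(c2ccccc2)C/C=C(C)/C=C/[C@H]1C(C)=C[C@H](O)CC1(C)C | intermediate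
13 | (2E,4E,6E)-2,7-dimethylocta-2,4,6-trienedial | O=C/C(C)=C/C=C/C=C(C)/C=O | starting material
14 | ylide of 12: [(2E,4E)-5-[(1R,4R)-4-hydroxy-2,6,6-trimethylcyclohex-2-en-1-yl]-3-methylpenta-2,4-dien-1-ylidene]triphenyl-λ5-phosphane | c2ccccc2P(c2ccccc2)(c2ccccc2)=C/C=C(C)/C=C/[C@H]1C(C)=C[C@H](O)CC1(C)C | intermediate
15 | (2E,4E,6E,8E,10E,12E)-13-[(1R,4R)-4-hydroxy-2,6,6-trimethylcyclohex-2-en-1-yl]-2,7,11-trimethyltrideca-2,4,6,8,10,12-hexaenal | O=C/C(C)=C/C=C/C=C(C)/C=C/C=C(C)/C=C/[C@H]1C(C)=C[C@H](O)CC1(C)C | intermediate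
16 | (2E,4E,6E,8E,10E,12E,14E)-15-[(1R,4R)-4-hydroxy-2,6,6-trimethylcyclohex-2-en-1-yl]-N-methoxy-N,4,9,13-tetramethylpentadeca-2,4,6,8,10,12,14-heptaenamide | CON(C)C(=O)/C=C/C(C)=C/C=C/C=C(C)/C=C/C=C(C)/C=C/[C@H]1C(C)=C[C@H](O)CC1(C)C | intermediate
17 | (2E,4E,6E,8E,10E,12E,14E)-15-[(1R,4R)-4-hydroxy-2,6,6-trimethylcyclohex-2-en-1-yl]-4,9,13-trimethylpentadeca-2,4,6,8,10,12,14-heptaenal | O=C/C=C/C(C)=C/C=C/C=C(C)/C=C/C=C(C)/C=C/[C@H]1C(C)=C[C@H](O)CC1(C)C | intermediate
18 | (2E)-dodec-2-enoic acid | CCCCCCCCC/C=C/C(=O)O | starting material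
19 | tributyl(iodomethyl)stannane | CCCC[Sn](CCCC)(CCCC)CI | starting material
20 | (tributylstannyl)methyl (2E)-dodec-2-enoate | CCCCCCCCC/C=C/C(=O)OC[Sn](CCCC)(CCCC)CCCC | intermediate
21 | 1-[(4R)-4-hydroxy-2,6,6-trimethylcyclohex-1-en-1-yl]-3-iodo-3-(triphenyl-λ5-phosphanylidene)propan-2-one | O=C(CC1=C(C)C[C@@H](O)CC1(C)C)C(I)=P(c2ccccc2)(c2ccccc2)c2ccccc2 | intermediate
22 | (3R,3'R,6'R)-3,3'-dihydroxy-9-iodo-19-nor-7,8-dihydro-β,ε-caroten-8-one (9Z by CIP, chain all-trans) | I\C(=C/C=C/C(C)=C/C=C/C=C(C)/C=C/C=C(C)/C=C/[C@H]1C(C)=C[C@H](O)CC1(C)C)C(=O)CC1=C(C)C[C@@H](O)CC1(C)C | intermediate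
23 | siphonein, (3R,3'R,6'R)-3,3'-dihydroxy-8-oxo-7,8-dihydro-β,ε-caroten-19-yl (2E)-dodec-2-enoate | CCCCCCCCC/C=C/C(=O)OC\C(=C/C=C/C(C)=C/C=C/C=C(C)/C=C/C=C(C)/C=C/[C@H]1C(C)=C[C@H](O)CC1(C)C)C(=O)CC1=C(C)C[C@@H](O)CC1(C)C | target

**Step count and risks**
Total step count: 13. Longest linear sequence: 7 steps (steps 6–11 and 13, from 9).

Steps most likely to fail:

1. Step 13 (Proposed new method). The doubly stabilised iodo ylide may olefinate the heptaenal too slowly; butyl may be transferred from tin in place of acyloxymethyl; or Pd(0) may ionise the allylic ester of the product, scrambling the C9=C10 geometry or exchanging the carboxylate. The fallback uses known chemistry only, sets out from 8, 17 and 18 and comes back at 23. Iodination and Wittig olefination are run as a separate operation and polyene iodide 22 is isolated by rapid filtration through neutral alumina in the dark. Iodide 22 is coupled with (tributylstannyl)methanol under standard hydroxymethyl Stille conditions [Pd(PPh3)4, dioxane, 80 °C] to give the triol siphonaxanthin F1. The primary allylic 19-hydroxyl of F1 is then acylated in preference to the two secondary hydroxyls with acid 18 (EDC·HCl, cat. DMAP, CH2Cl2, −20 °C) to give 23.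

2. Step 6. The enzymatic hydroxylation may stall at low conversion, over-oxidise the new carbinol to the 3-ketone, or lose facial control.

3. Step 3. Oxidative addition and transmetalation at the tetrasubstituted, neopentyl-flanked triflate may be slow, so that protodetriflation and self-condensation of the zinc enolate take over. The fallback sets out from 4 and comes back at 5. Stille coupling with tributyl(vinyl)stannane [Pd(PPh3)4, LiCl, THF, reflux] gives the diene F2. Hydroboration of the terminal vinyl group with 9-BBN and NaOH/H2O2 work-up gives the primary alcohol F3. Oxidation with TEMPO/PhI(OAc)2 in MeCN/H2O gives the acid F4, and EtI/K2CO3 in DMF gives 5.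

**Further compounds**
F1 | step 13 | siphonaxanthin, (3R,3'R,6'R)-3,19,3'-trihydroxy-7,8-dihydro-β,ε-caroten-8-one | OC\C(=C/C=C/C(C)=C/C=C/C=C(C)/C=C/C=C(C)/C=C/[C@H]1C(C)=C[C@H](O)CC1(C)C)C(=O)CC1=C(C)C[C@@H](O)CC1(C)C
F2 | step 3 | tert-butyl{[(1R)-4-ethenyl-3,5,5-trimethylcyclohex-3-en-1-yl]oxy}dimethylsilane | C=CC1=C(C)C[C@@H](O[Si](C)(C)C(C)(C)C)CC1(C)C
F3 | step 3 | 2-[(4R)-4-[(tert-butyldimethylsilyl)oxy]-2,6,6-trimethylcyclohex-1-en-1-yl]ethan-1-ol | OCCC1=C(C)C[C@@H](O[Si](C)(C)C(C)(C)C)CC1(C)C
F4 | step 3 | 2-[(4R)-4-[(tert-butyldimethylsilyl)oxy]-2,6,6-trimethylcyclohex-1-en-1-yl]acetic acid | OC(=O)CC1=C(C)C[C@@H](O[Si](C)(C)C(C)(C)C)CC1(C)C
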